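The oxolane is closed last, between O1 and the benzylic carbon C2, by reductive cycloetherification of an open-chain γ-hydroxy aryl ketone: the C5 hydroxyl adds to the C2 carbonyl, water is lost and Et3SiH reduces the 2-aryl oxocarbenium ion. The step exploits the cis pair of substituents on ring carbons C3 (CH2OH) and C4 (trimethoxybenzyl): both shield one face of the O1=C2 cation, so hydride enters C2 anti to them and the aryl group ends on their face, giving the contra-thermodynamic all-cis (2R,3R,4R) ring that a benzylic-cation closure would miss. The (2R,3R)-keto diol comes from a tandem dithiane conjugate addition–benzylation on (5R)-menthyloxybutenolide.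

Key step: step 6

Assumption: the (5R)-menthyloxybutenolide is taken as a purchasable reagent, and the γ-hydroxy aryl ketone is drawn as its open-chain tautomer, which is expected to dominate for a conjugated aryl ketone; any ring-closed hemiketal present at equilibrium is simply the first intermediate of the key step.

Step 1
Reactants: 1 3,4,5-trimethoxybenzaldehyde; 2 propane-1,3-dithiol
Product: 3 2-(3,4,5-trimethoxyphenyl)-1,3-dithiane
Conditions: BF3·OEt2 (cat.), CH2Cl2, 0 °C → rt
Reagents that add atoms: none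
Why: Lewis-acid-catalysed dithioacetalisation of an aromatic aldehyde turns the future C2 into an acyl-anion equivalent at the ketone oxidation level (Corey–Seebach umpolung).

Step 2
Reactants: 4 (2,4,5-trimethoxyphenyl)methanol
Product: 5 1-(bromomethyl)-2,4,5-trimethoxybenzene
Conditions: PBr3 (0.4 equiv), Et2O, 0 °C; cold NaHCO3 wash, used at once
Reagents that add atoms: PBr3, BrP(Br)Br
Why: Bromination of an activated benzylic alcohol with PBr3 should be fast at 0 °C; the electron-rich bromide is labile and is therefore made cold and not stored.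

Step 3
Reactants: 3 2-(3,4,5-trimethoxyphenyl)-1,3-dithiane; 6 (5R)-5-[(1R,2S,5R)-menthyloxy]furan-2(5H)-one; 5 1-(bromomethyl)-2,4,5-trimethoxybenzene
Product: 9 (3R,4R,5R)-5-[(1R,2S,5R)-menthyloxy]-3-(2,4,5-trimethoxybenzyl)-4-[2-(3,4,5-trimethoxyphenyl)-1,3-dithian-2-yl]dihydrofuran-2(3H)-one, via lithiated dithiane 7 (not isolated), via lactone lithium enolate 8 (not isolated)
Conditions: n-BuLi, THF, −78 → −20 °C; then 6, −78 °C; then 5, DMPU, −78 → −20 °C
Reagents that add atoms: none
Why: Tandem conjugate addition–enolate alkylation on a γ-alkoxybutenolide: the soft 2-aryl-2-lithiodithiane should add 1,4 to C4 of 6 anti to the C5 menthyloxy group, and enolate 8 should be benzylated at C3 anti to the bulky dithianyl group, so the acetal centre relays into the trans,trans lactone and fixes the future C3 and C4 of the target in one flask.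

Step 4
Reactants: 9 (3R,4R,5R)-5-[(1R,2S,5R)-menthyloxy]-3-(2,4,5-trimethoxybenzyl)-4-[2-(3,4,5-trimethoxyphenyl)-1,3-dithian-2-yl]dihydrofuran-2(3H)-one
Product: 10 (2R,3R)-2-(2,4,5-trimethoxybenzyl)-3-[2-(3,4,5-trimethoxyphenyl)-1,3-dithian-2-yl]butane-1,4-diol
Conditions: LiAlH4, THF, 0 °C → rt; aqueous NaOH work-up
Reagents that add atoms: none
Why: Hydride reduction of the acylal-type lactone should run through to the 1,4-diol (lactone carbonyl and unmasked acetal aldehyde both to CH2OH), expelling menthol and erasing the auxiliary centre while the dithiane and the two carbon stereocentres are untouched.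

Step 5
Reactants: 10 (2R,3R)-2-(2,4,5-trimethoxybenzyl)-3-[2-(3,4,5-trimethoxyphenyl)-1,3-dithian-2-yl]butane-1,4-diol
Product: 11 (2R,3R)-4-hydroxy-2-(hydroxymethyl)-3-(2,4,5-trimethoxybenzyl)-1-(3,4,5-trimethoxyphenyl)butan-1-one
Conditions: Hg(ClO4)2 (2.2 equiv), CaCO3, THF–H2O (5:1), 0 °C, short contact; filtration
Reagents that add atoms: water, O
Why: Thiophilic mercury-assisted hydrolysis of the dithioketal, buffered with CaCO3, should release the aryl ketone at 0 °C without free acid or base, so the β-hydroxy ketone and its α-stereocentre (future C3) are not exposed to enolising conditions.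

Step 6
Reactants: 11 (2R,3R)-4-hydroxy-2-(hydroxymethyl)-3-(2,4,5-trimethoxybenzyl)-1-(3,4,5-trimethoxyphenyl)butan-1-one
Product: 14 [(2R,3R,4R)-4-(2,4,5-trimethoxybenzyl)-2-(3,4,5-trimethoxyphenyl)oxolan-3-yl]methanol, via cyclic hemiketal 12 (not isolated), via oxocarbenium ion 13 (not isolated)
Conditions: Et3SiH (5 equiv), BF3·OEt2 (2.5 equiv), CH2Cl2, −78 → −40 °C; Et3N then aq. NaHCO3 at −40 °C
Reagents that add atoms: none
Why: BF3·OEt2 activates the aryl ketone, the primary C5 hydroxyl adds to give hemiketal 12 (the O1–C2 bond), ionisation gives the 2-aryl oxocarbenium ion 13 and Et3SiH transfers hydride to C2; this is the reductive etherification of a hydroxy ketone, the reaction type used for silane reduction of 2-aryl lactols. The only ring closed is the oxolane, by 5-exo-trig attack of O1 on C2; the C3 hydroxymethyl oxygen could only form an oxetane and should stay out. C2 is the one new stereocentre and is set under substrate control: in the envelope of 13 with C4 as the flap the C4 benzyl group is pseudo-equatorial and the C3 CH2OH group lies on the same face, so inside attack of hydride should occur on the opposite face, leaving H trans and the aryl group cis to both (2R). The selectivity needed is kinetic, for the least stable all-cis isomer, so low temperature and excess silane are used to let hydride capture outrun loss of the C3 proton to the 2-aryl-4,5-dihydrofuran (C3 epimerisation) and re-ionisation of the product at C2. The 3,4,5-trimethoxyphenyl group, a weaker cation stabiliser than a 4-alkoxyphenyl group, should help the kinetic benzylic ether survive.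

Compound list
1 | 3,4,5-trimethoxybenzaldehyde | COc1cc(C=O)cc(OC)c1OC | starting material
2 | propane-1,3-dithiol | SCCCS | starting material
3 | 2-(3,4,5-trimethoxyphenyl)-1,3-dithiane | COc1cc(C2SCCCS2)cc(OC)c1OC | intermediate
4 | (2,4,5-trimethoxyphenyl)methanol | COc1cc(OC)c(OC)cc1CO | starting material
5 | 1-(bromomethyl)-2,4,5-trimethoxybenzene | COc1cc(OC)c(OC)cc1CBr | intermediate
6 | (5R)-5-[(1R,2S,5R)-menthyloxy]furan-2(5H)-one | O=C1C=C[C@H](O[C@@H]2C[C@H](C)CC[C@H]2C(C)C)O1 | starting material
7 | 2-lithio-2-(3,4,5-trimethoxyphenyl)-1,3-dithiane | [Li]C1(c2cc(OC)c(OC)c(OC)c2)SCCCS1 | intermediate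
8 | lithium enolate of (4R,5R)-5-[(1R,2S,5R)-menthyloxy]-4-[2-(3,4,5-trimethoxyphenyl)-1,3-dithian-2-yl]dihydrofuran-2(3H)-one | [Li]OC1=C[C@@H](C2(c3cc(OC)c(OC)c(OC)c3)SCCCS2)[C@H](O[C@@H]2C[C@H](C)CC[C@H]2C(C)C)O1 | intermediate
9 | (3R,4R,5R)-5-[(1R,2S,5R)-menthyloxy]-3-(2,4,5-trimethoxybenzyl)-4-[2-(3,4,5-trimethoxyphenyl)-1,3-dithian-2-yl]dihydrofuran-2(3H)-one | COc1cc(OC)c(OC)cc1C[C@H]1C(=O)O[C@@H](O[C@@H]2C[C@H](C)CC[C@H]2C(C)C)[C@@H]1C1(c2cc(OC)c(OC)c(OC)c2)SCCCS1 | intermediate
10 | (2R,3R)-2-(2,4,5-trimethoxybenzyl)-3-[2-(3,4,5-trimethoxyphenyl)-1,3-dithian-2-yl]butane-1,4-diol | COc1cc(OC)c(OC)cc1C[C@@H](CO)[C@H](CO)C1(c2cc(OC)c(OC)c(OC)c2)SCCCS1 | intermediate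
11 | (2R,3R)-4-hydroxy-2-(hydroxymethyl)-3-(2,4,5-trimethoxybenzyl)-1-(3,4,5-trimethoxyphenyl)butan-1-one | COc1cc(OC)c(OC)cc1C[C@@H](CO)[C@H](CO)C(=O)c1cc(OC)c(OC)c(OC)c1 | intermediate
12 | (3R,4R)-3-(hydroxymethyl)-4-(2,4,5-trimethoxybenzyl)-2-(3,4,5-trimethoxyphenyl)oxolan-2-ol, both C2 epimers | COc1cc(OC)c(OC)cc1C[C@H]1COC(O)(c2cc(OC)c(OC)c(OC)c2)[C@H]1CO | intermediate
13 | (3R,4R)-3-(hydroxymethyl)-4-(2,4,5-trimethoxybenzyl)-2-(3,4,5-trimethoxyphenyl)-4,5-dihydro-3H-furan-1-ium | COc1cc(OC)c(OC)cc1C[C@H]1C[O+]=C(c2cc(OC)c(OC)c(OC)c2)[C@H]1CO | intermediate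
14 | [(2R,3R,4R)-4-(2,4,5-trimethoxybenzyl)-2-(3,4,5-trimethoxyphenyl)oxolan-3-yl]methanol, all-cis | COc1cc(OC)c(OC)cc1C[C@H]1CO[C@@H](c2cc(OC)c(OC)c(OC)c2)[C@H]1CO | target

Total step count: 6
Longest linear sequence: 5 steps (steps 1, 3, 4, 5 and 6; step 2 is a side branch).

Steps most likely to fail

Step 6. Hydride capture of cation 13 may not be face-selective enough, the C3 centre may be lost by reversible proton loss to the enol ether before reduction, or the product may re-ionise at C2 under the Lewis acid. The fallback gives up the cation for a hydrogenation and turns the troublesome enol ether into the substrate. It sets out from 11: mild acid-catalysed cyclodehydration (PPTS, 4 Å molecular sieves, benzene, 50 °C) should make the same O1–C2 closure and carry on to [(4R)-4-(2,4,5-trimethoxybenzyl)-2-(3,4,5-trimethoxyphenyl)-4,5-dihydrofuran-3-yl]methanol F1, in which C3 is deliberately planar. Syn-hydrogenation of its C2=C3 bond (H2, Rh/Al2O3, EtOAc, trace Et3N) from the face anti to the C4 benzyl group should then set C2–H and C3–H together on that face and come back to the route at 14.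

Step 3. C-benzylation of the hindered enolate 8 may be outrun by decomposition of the labile bromide 5, by O-alkylation or by proton transfer. The fallback sets out from enolate 8, which is trapped at −78 °C with commercial 2,4,5-trimethoxybenzaldehyde (COc1cc(OC)c(OC)cc1C=O) in a tandem Michael–aldol reaction, the most dependable trap for such enolates. This should give the 3,4-trans aldol adduct (3S,4R,5R)-3-[hydroxy(2,4,5-trimethoxyphenyl)methyl]-5-[(1R,2S,5R)-menthyloxy]-4-[2-(3,4,5-trimethoxyphenyl)-1,3-dithian-2-yl]dihydrofuran-2(3H)-one F2 as a pair of carbinol epimers. Its strongly activated benzylic hydroxyl is then removed by ionic hydrogenation (Et3SiH, TFA, CH2Cl2, 0 °C), which the dithiane and the acylal-type acetal should tolerate, and the route is rejoined at 9; step 2 is then not needed.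

Step 5. Unmasking the ketone beside two free hydroxyls may go wrong through mercuration of the electron-rich trimethoxybenzyl ring, arrest at a cyclic O,S-ketal, or loss of the C3 configuration and dehydration of the β-hydroxy ketone if hydrolysis is slow. The fallback removes the dithiane earlier and adjusts the oxidation level afterwards. It sets out from 9: metal-free alkylative hydrolysis (MeI, CaCO3, MeCN–H2O, 50 °C) should give (3R,4R,5R)-5-[(1R,2S,5R)-menthyloxy]-3-(2,4,5-trimethoxybenzyl)-4-(3,4,5-trimethoxybenzoyl)dihydrofuran-2(3H)-one F3, whose all-trans ring is the stable arrangement. LiAlH4 in THF then reduces ketone and acetal lactone together to (2R,3R)-2-[hydroxy(3,4,5-trimethoxyphenyl)methyl]-3-(2,4,5-trimethoxybenzyl)butane-1,4-diol F4 (both carbinol epimers, menthol released). Activated MnO2 in CH2Cl2 should oxidise only the secondary benzylic hydroxyl, so the route is rejoined at 11.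

Further compounds
F1 | step 6 | [(4R)-4-(2,4,5-trimethoxybenzyl)-2-(3,4,5-trimethoxyphenyl)-4,5-dihydrofuran-3-yl]methanol | COc1cc(OC)c(OC)cc1C[C@H]1COC(c2cc(OC)c(OC)c(OC)c2)=C1CO
F2 | step 3 | (3S,4R,5R)-3-[hydroxy(2,4,5-trimethoxyphenyl)methyl]-5-[(1R,2S,5R)-menthyloxy]-4-[2-(3,4,5-trimethoxyphenyl)-1,3-dithian-2-yl]dihydrofuran-2(3H)-one, both carbinol epimers | COc1cc(OC)c(OC)cc1C(O)[C@H]1C(=O)O[C@@H](O[C@@H]2C[C@H](C)CC[C@H]2C(C)C)[C@@H]1C1(c2cc(OC)c(OC)c(OC)c2)SCCCS1
F3 | step 5 | (3R,4R,5R)-5-[(1R,2S,5R)-menthyloxy]-3-(2,4,5-trimethoxybenzyl)-4-(3,4,5-trimethoxybenzoyl)dihydrofuran-2(3H)-one | COc1cc(OC)c(OC)cc1C[C@H]1C(=O)O[C@@H](O[C@@H]2C[C@H](C)CC[C@H]2C(C)C)[C@@H]1C(=O)c1cc(OC)c(OC)c(OC)c1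
F4 | step 5 | (2R,3R)-2-[hydroxy(3,4,5-trimethoxyphenyl)methyl]-3-(2,4,5-trimethoxybenzyl)butane-1,4-diol, both carbinol epimers | COc1cc(OC)c(OC)cc1C[C@@H](CO)[C@H](CO)C(O)c1cc(OC)c(OC)c(OC)c1
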